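**Retrosynthetic overview**

- Reutericyclin C 15 is cut at the C3–acetyl bond (O-acetylation, then O-to-C migration) to the N-enoyl tetramic acid 13. Unmasking C4 leads back to ketal imide 12, and the N1–acyl bond leads back to lactam 9 and enoyl chloride 11.
- Key disconnection: the N1–C5 bond of 9 goes back to the achiral dioxazolone 8. An iridium acyl nitrenoid inserts into one enantiotopic C5–H bond, which closes the pyrrolidinone (the only ring) and sets C5 (the only stereocentre) in the same step.
- 8 comes from hydroxamic acid 7, ketal ester 6 and β-keto ester 4, which is made from 4-methylpentanoic acid 1 and Meldrum's acid 2.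
- Feature used: in the pyrrolidine-2,4-dione ring, C5 is the γ-carbon of the chain N1–C2(=O)–C3–C4–C5. The ring is therefore a γ-lactam whose N1–C5 bond maps onto a methylene C–H bond of achiral 6-methyl-3-oxoheptanoic acid, with C4 carried as a dioxolane.

Key step: step 5

Assumption: the (S,S)-diamine ligand is written as the one that delivers the (R)-lactam. The sense of induction on this substrate is to be confirmed on a trial run, and the commercially available (R,R)-antipode is used instead if it proves opposite.

**Route**

Step 1
Reactants: 1 4-methylpentanoic acid; 2 Meldrum's acid (2,2-dimethyl-1,3-dioxane-4,6-dione)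
Product: 4 methyl 6-methyl-3-oxoheptanoate, via acyl Meldrum's acid 3 (not isolated)
Conditions: N,N'-dicyclohexylcarbodiimide, DMAP, CH2Cl2, 0 °C to rt; filter, dilute aq. KHSO4 wash; then MeOH, reflux
Reagents that add atoms: methanol, CO
Why: Carbodiimide/DMAP C-acylation of Meldrum's acid followed by methanolysis of the acyl Meldrum's acid (loss of acetone and CO2 through the acylketene) is the standard two-carbon homologation of a carboxylic acid to a β-keto ester.

Step 2
Reactants: 4 methyl 6-methyl-3-oxoheptanoate; 5 ethylene glycol
Product: 6 methyl 2-[2-(3-methylbutyl)-1,3-dioxolan-2-yl]acetate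
Conditions: p-TsOH·H2O (cat.), toluene, reflux, Dean–Stark trap
Reagents that add atoms: none
Why: Acid-catalysed ketalisation with azeotropic removal of water converts the ketone of a β-keto ester into its dioxolane, which removes the enolisable 1,3-dicarbonyl unit before the hydroxylamine and nitrenoid steps, and any ester exchange with the glycol is harmless because either ester gives 7 in step 3.

Step 3
Reactants: 6 methyl 2-[2-(3-methylbutyl)-1,3-dioxolan-2-yl]acetate
Product: 7 N-hydroxy-2-[2-(3-methylbutyl)-1,3-dioxolan-2-yl]acetamide
Conditions: NH2OH·HCl, KOH, MeOH, 0 °C to rt; cold aq. NaH2PO4 to pH about 6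
Reagents that add atoms: hydroxylamine (used as its hydrochloride), NO
Why: Aminolysis of a methyl ester by free hydroxylamine under basic conditions is the usual hydroxamic acid synthesis, the base-stable ketal prevents the isoxazolone formation that a free β-keto ester would undergo, and the near-neutral work-up keeps the ketal intact.

Step 4
Reactants: 7 N-hydroxy-2-[2-(3-methylbutyl)-1,3-dioxolan-2-yl]acetamide
Product: 8 3-{[2-(3-methylbutyl)-1,3-dioxolan-2-yl]methyl}-1,4,2-dioxazol-5-one
Conditions: 1,1'-carbonyldiimidazole, CH2Cl2, rt; quick cold aq. NaH2PO4 wash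
Reagents that add atoms: 1,1'-carbonyldiimidazole, O=C(n1ccnc1)n1ccnc1
Why: Cyclocarbonylation of a hydroxamic acid with carbonyldiimidazole (O-acylation, then closure of the imidate oxygen onto the activated carbonyl) is the standard route to 1,4,2-dioxazol-5-ones and runs under neutral conditions that the ketal tolerates.

Step 5
Reactants: 8 3-{[2-(3-methylbutyl)-1,3-dioxolan-2-yl]methyl}-1,4,2-dioxazol-5-one
Product: 9 (R)-6-(2-methylpropyl)-1,4-dioxa-7-azaspiro[4.4]nonan-8-one
Conditions: Cp*IrCl[(S,S)-TsNCHPhCHPhNH2] (5 mol%, preformed from [Cp*IrCl2]2, (S,S)-N-tosyl-1,2-diphenylethylenediamine and Et3N), Na[B(3,5-(CF3)2C6H3)4] (5 mol%), CH2Cl2, 35 °C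
Reagents that add atoms: none
Why: Chloride abstraction gives a cationic trivalent iridium centre that binds the dioxazolone nitrogen and, on loss of CO2, becomes an electrophilic iridium acyl nitrenoid whose nitrogen inserts into a C5–H bond in a concerted, asynchronous hydride-transfer and C–N bond-forming event. The closest known reaction type is the iridium- and ruthenium-catalysed enantioselective intramolecular C(sp3)–H amidation of 3-alkyl-1,4,2-dioxazol-5-ones to γ-lactams, which includes unactivated methylene groups, so the step is that reaction on a new substrate. The pyrrolidinone ring is closed by N1–C5 bond formation, a 1,5 C–H insertion through a six-centre array (N1, C2, C3, C4, C5 and the migrating hydrogen) that gives the five-membered lactam. C5 is set by the chiral diamine ligand, whose N–H hydrogen-bonds to the nitrenoid carbonyl while the sulfonamide aryl group blocks one side, so that only one of the two enantiotopic C5–H bonds can reach nitrogen. The step needs site selectivity for the γ-methylene over the dioxolane OCH2 groups and the next chain methylene (both six-membered closures) and over the tertiary C–H (seven-membered closure), which the kinetic preference for five-membered closure and the Thorpe–Ingold effect of the quaternary ketal carbon should secure, and it needs insertion to outrun Curtius-type rearrangement to the isocyanate, which the electron-rich anionic N,N'-chelate should suppress. The ketal carbon inductively deactivates the C5–H bonds, so a longer reaction time or a higher loading may be needed, but it keeps C4 at the ketone level without an enol that the nitrenoid could attack.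

Step 6
Reactants: 10 (E)-dodec-2-enoic acid
Product: 11 (E)-dodec-2-enoyl chloride
Conditions: (COCl)2, DMF (cat.), CH2Cl2, 0 °C to rt; concentrate and use crude
Reagents that add atoms: oxalyl chloride, O=C(Cl)C(=O)Cl
Why: Vilsmeier-type activation with oxalyl chloride and catalytic DMF converts the enoic acid into its chloride at low temperature without isomerising the E-alkene.

Step 7
Reactants: 9 (R)-6-(2-methylpropyl)-1,4-dioxa-7-azaspiro[4.4]nonan-8-one; 11 (E)-dodec-2-enoyl chloride
Product: 12 (R)-7-[(E)-dodec-2-enoyl]-6-(2-methylpropyl)-1,4-dioxa-7-azaspiro[4.4]nonan-8-one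
Conditions: n-BuLi, THF, −78 °C; then 11, −78 to 0 °C
Reagents that add atoms: none
Why: Deprotonation of the lactam N–H (the only acidic site, C5 being non-enolisable next to the ketal) gives a lithium amide that is acylated on nitrogen by the acid chloride, the usual N-acylation of lactams and oxazolidinones with enoyl chlorides, so the C5 configuration is untouched.

Step 8
Reactants: 12 (R)-7-[(E)-dodec-2-enoyl]-6-(2-methylpropyl)-1,4-dioxa-7-azaspiro[4.4]nonan-8-one
Product: 13 (R)-1-[(E)-dodec-2-enoyl]-5-(2-methylpropyl)pyrrolidine-2,4-dione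
Conditions: TFA–H2O (9:1), CH2Cl2, 0 °C to rt
Reagents that add atoms: water, O
Why: Acid-catalysed hydrolysis of the dioxolane through its oxocarbenium ion releases the C4 ketone, the imide and the E-enoyl group are stable to aqueous acid, and the absence of base should keep C5 from epimerising.

Step 9
Reactants: 13 (R)-1-[(E)-dodec-2-enoyl]-5-(2-methylpropyl)pyrrolidine-2,4-dione
Product: 15 Reutericyclin C [(R)-3-acetyl-1-[(E)-dodec-2-enoyl]-4-hydroxy-5-(2-methylpropyl)-1,5-dihydro-2H-pyrrol-2-one], via enol acetate 14 (not isolated)
Conditions: AcOH, N,N'-dicyclohexylcarbodiimide, DMAP (1.3 equiv), CH2Cl2, 0 °C to rt; dilute aq. KHSO4 work-up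
Reagents that add atoms: acetic acid, CC(=O)O
Why: Carbodiimide/DMAP O-acetylation of the C4 enol followed by DMAP-mediated Steglich-type migration of the acetyl group from O4 to C3 through an acetylpyridinium–enolate ion pair is the standard 3-acylation of tetramic acids (well established for N-alkoxycarbonyl ones, the closest relatives of this N-acyl one), and the strongly acidic chelated product, held as its enolate, drives the migration and shields C5 from deprotonation.

**Compound list**

1 | 4-methylpentanoic acid | CC(C)CCC(=O)O | starting material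
2 | Meldrum's acid (2,2-dimethyl-1,3-dioxane-4,6-dione) | CC1(C)OC(=O)CC(=O)O1 | starting material
3 | 5-(1-hydroxy-4-methylpentylidene)-2,2-dimethyl-1,3-dioxane-4,6-dione (acyl Meldrum's acid, not isolated) | CC(C)CCC(O)=C1C(=O)OC(C)(C)OC1=O | intermediate
4 | methyl 6-methyl-3-oxoheptanoate | CC(C)CCC(=O)CC(=O)OC | intermediate
5 | ethylene glycol | OCCO | starting material
6 | methyl 2-[2-(3-methylbutyl)-1,3-dioxolan-2-yl]acetate | COC(=O)CC1(CCC(C)C)OCCO1 | intermediate
7 | N-hydroxy-2-[2-(3-methylbutyl)-1,3-dioxolan-2-yl]acetamide | CC(C)CCC1(CC(=O)NO)OCCO1 | intermediate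
8 | 3-{[2-(3-methylbutyl)-1,3-dioxolan-2-yl]methyl}-1,4,2-dioxazol-5-one | CC(C)CCC1(CC2=NOC(=O)O2)OCCO1 | intermediate
9 | (R)-6-(2-methylpropyl)-1,4-dioxa-7-azaspiro[4.4]nonan-8-one | O=C1CC2(OCCO2)[C@@H](CC(C)C)N1 | intermediate
10 | (E)-dodec-2-enoic acid | CCCCCCCCC/C=C/C(=O)O | starting material
11 | (E)-dodec-2-enoyl chloride | CCCCCCCCC/C=C/C(=O)Cl | intermediate
12 | (R)-7-[(E)-dodec-2-enoyl]-6-(2-methylpropyl)-1,4-dioxa-7-azaspiro[4.4]nonan-8-one | CCCCCCCCC/C=C/C(=O)N1C(=O)CC2(OCCO2)[C@H]1CC(C)C | intermediate
13 | (R)-1-[(E)-dodec-2-enoyl]-5-(2-methylpropyl)pyrrolidine-2,4-dione | CCCCCCCCC/C=C/C(=O)N1C(=O)CC(=O)[C@H]1CC(C)C | intermediate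
14 | (R)-1-[(E)-dodec-2-enoyl]-2-(2-methylpropyl)-5-oxo-2,5-dihydro-1H-pyrrol-3-yl acetate (enol acetate, not isolated) | CCCCCCCCC/C=C/C(=O)N1C(=O)C=C(OC(C)=O)[C@H]1CC(C)C | intermediate
15 | Reutericyclin C, (R)-3-acetyl-1-[(E)-dodec-2-enoyl]-4-hydroxy-5-(2-methylpropyl)-1,5-dihydro-2H-pyrrol-2-one | CCCCCCCCC/C=C/C(=O)N1C(=O)C(C(C)=O)=C(O)[C@H]1CC(C)C | target

**Step count**

Total: 9 steps. Longest linear sequence: 8 steps (steps 1 to 5, then 7 to 9), with a one-step branch (step 6) for the acid chloride.

**Steps most likely to fail**

1. Step 5. The ligand may discriminate the two enantiotopic C5–H bonds poorly on a substrate that offers no aryl or π group to hold. Insertion into the inductively deactivated methylene may also be slow enough for Curtius-type rearrangement, insertion at a dioxolane OCH2 group or capture of the nitrenoid by a ketal oxygen to compete. The fallback buys the stereocentre from the chiral pool instead of making it by catalysis; it sets out from Meldrum's acid 2 and returns at lactam 9. Commercial N-phthaloyl-D-leucine (CC(C)C[C@@H](N1C(=O)c2ccccc2C1=O)C(=O)O) is coupled to 2 under the carbodiimide/DMAP conditions of step 1 to give the acyl Meldrum's adduct F1. This is not isolated but heated in methanol to give methyl (R)-4-(1,3-dioxoisoindolin-2-yl)-6-methyl-3-oxoheptanoate F2. The ketone is ketalised with 1,2-bis(trimethylsilyloxy)ethane and catalytic TMSOTf in CH2Cl2 at low temperature, conditions chosen to spare the α-phthalimido ketone from enolisation, to give methyl (R)-2-{2-[1-(1,3-dioxoisoindolin-2-yl)-3-methylbutyl]-1,3-dioxolan-2-yl}acetate F3. Hydrazine hydrate in ethanol removes the phthaloyl group, and the liberated methyl (R)-2-[2-(1-amino-3-methylbutyl)-1,3-dioxolan-2-yl]acetate F4 should close spontaneously onto its ester to give 9, from which steps 7 to 9 follow unchanged.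

2. Step 9. The 4-acetoxy pyrrolinone 14 carries an acidic C5–H and may epimerise under DMAP before the acetyl group migrates. DMAP may also attack the N-enoyl group (acyl transfer or conjugate addition), or the migration may stall at the enol acetate. The fallback installs the C3 acetyl group before the N-acyl group exists and without amine base; it sets out from lactam 9, returns at target 15, and also bypasses steps 7 and 8. Aqueous acid hydrolysis of 9 gives (R)-5-(2-methylpropyl)pyrrolidine-2,4-dione F5. Acetyl chloride in BF3·OEt2 at about 70 °C gives the difluoroboron chelate of the 3-acetyl tetramic acid F6 by Lewis-acid-mediated direct C-acylation. Methanolysis releases (R)-3-acetyl-4-hydroxy-5-(2-methylpropyl)-1,5-dihydro-2H-pyrrol-2-one F7. Double deprotonation with n-BuLi in THF at −78 °C and N-acylation of the dianion with enoyl chloride 11 gives 15. This last acylation has its own risk of C5 epimerisation and must be run cold and briefly.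

3. Step 7. On the hindered lithium amide, flanked by the C5 isobutyl group and the spiro ketal, the enoyl chloride may undergo γ-deprotonation to a vinylketene or conjugate addition instead of N-acylation. The fallback acylates with a small, non-enolisable-at-γ electrophile and builds the alkene afterwards; it sets out from lactam 9 and returns at imide 12. Lithiation of 9 (n-BuLi, THF, −78 °C) and reaction with bromoacetyl bromide gives (R)-7-(2-bromoacetyl)-6-(2-methylpropyl)-1,4-dioxa-7-azaspiro[4.4]nonan-8-one F8. Michaelis–Arbuzov reaction with triethyl phosphite gives diethyl {2-oxo-2-[(R)-6-(2-methylpropyl)-8-oxo-1,4-dioxa-7-azaspiro[4.4]nonan-7-yl]ethyl}phosphonate F9. Horner–Wadsworth–Emmons olefination with decanal (LiCl, i-Pr2NEt, MeCN, rt) should give the E-enoyl imide 12.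

**Further compounds**

F1 | step 5 | (R)-5-[2-(1,3-dioxoisoindolin-2-yl)-1-hydroxy-4-methylpentylidene]-2,2-dimethyl-1,3-dioxane-4,6-dione | CC(C)C[C@@H](N1C(=O)c2ccccc2C1=O)C(O)=C3C(=O)OC(C)(C)OC3=O
F2 | step 5 | methyl (R)-4-(1,3-dioxoisoindolin-2-yl)-6-methyl-3-oxoheptanoate | COC(=O)CC(=O)[C@@H](CC(C)C)N1C(=O)c2ccccc2C1=O
F3 | step 5 | methyl (R)-2-{2-[1-(1,3-dioxoisoindolin-2-yl)-3-methylbutyl]-1,3-dioxolan-2-yl}acetate | COC(=O)CC1(OCCO1)[C@@H](CC(C)C)N2C(=O)c3ccccc3C2=O
F4 | step 5 | methyl (R)-2-[2-(1-amino-3-methylbutyl)-1,3-dioxolan-2-yl]acetate | COC(=O)CC1(OCCO1)[C@@H](CC(C)C)N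
F5 | step 9 | (R)-5-(2-methylpropyl)pyrrolidine-2,4-dione | O=C1CC(=O)[C@@H](CC(C)C)N1
F6 | step 9 | difluoroboron chelate of (R)-3-acetyl-4-hydroxy-5-(2-methylpropyl)-1,5-dihydro-2H-pyrrol-2-one (boron bridging the C4 oxygen and the acetyl oxygen) | CC1=[O+][B-](F)(F)OC2=C1C(=O)N[C@@H]2CC(C)C
F7 | step 9 | (R)-3-acetyl-4-hydroxy-5-(2-methylpropyl)-1,5-dihydro-2H-pyrrol-2-one | CC(=O)C1=C(O)[C@@H](CC(C)C)NC1=O
F8 | step 7 | (R)-7-(2-bromoacetyl)-6-(2-methylpropyl)-1,4-dioxa-7-azaspiro[4.4]nonan-8-one | O=C(CBr)N1C(=O)CC2(OCCO2)[C@H]1CC(C)C
F9 | step 7 | diethyl {2-oxo-2-[(R)-6-(2-methylpropyl)-8-oxo-1,4-dioxa-7-azaspiro[4.4]nonan-7-yl]ethyl}phosphonate | CCOP(=O)(OCC)CC(=O)N1C(=O)CC2(OCCO2)[C@H]1CC(C)C
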